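**Retrosynthetic overview**

- Ring numbering used throughout: C1 (CH3, Cl), C2, C3 (CH3, Br), C4 (chlorovinyl), C5, C6 (Br). The strategy rests on the adjacent heteroatom-bearing carbons C1 (fully substituted, methyl-bearing) and C6 (secondary) of the cyclohexane, which are read as a masked α-hydroxy ketone with the carbinol at C1 and the carbonyl at C6.
- Late stage: C3–Br comes from HBr addition to a C3 methylidene, and the chlorovinyl group from cross-metathesis of an (E)-propenyl group. C1–Cl and C6–Br come from the ketol by directed reduction, epoxide formation, chloride opening at C1 and bromide displacement at C6.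
- Key disconnection C1–C6: a chiral carbene-catalysed crossed benzoin reaction of an acyclic keto aldehyde (C6 aldehyde, C1 methyl ketone) closes the only ring, the cyclohexane.
- The keto aldehyde comes from a Johnson–Claisen rearrangement that sets C4 by chirality transfer from (S)-but-3-yn-2-ol; the chain is assembled by Sonogashira coupling with a 2-bromoallyl dithiane (masked methyl ketone).

Key step: step 7

Remark: in the Why lines the ring atoms keep the numbering C1–C6 given above, also where the systematic name of an intermediate numbers the ring differently.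

Assumption: the (5aS,10bR) antipode of 2-(pentafluorophenyl)-5a,10b-dihydro-4H,6H-indeno[2,1-b][1,2,4]triazolo[4,3-d][1,4]oxazin-2-ium tetrafluoroborate is taken as the one matched to the (S) centre at C4 for formation of the (S) carbinol at C1; if the sense is the reverse, the (5aR,10bS) salt is used with nothing else changed.

**Route**

Step 1
Reactants: 1 2-methyl-1,3-dithiane; 2 2,3-dibromoprop-1-ene
Product: 4 2-(2-bromoprop-2-en-1-yl)-2-methyl-1,3-dithiane, via 2-lithio-2-methyl-1,3-dithiane 3 (not isolated)
Conditions: n-BuLi, THF, −30 °C; then 2, −78 → 0 °C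
Reagents that add atoms: none
Why: Corey–Seebach alkylation, in which the sulfur-stabilised carbanion displaces the allylic bromide (direct or allylic attack give the same product) while the vinylic bromide is inert; no stereocentre is formed.

Step 2
Reactants: 4 2-(2-bromoprop-2-en-1-yl)-2-methyl-1,3-dithiane; 5 (S)-but-3-yn-2-ol
Product: 6 (2S)-5-methylidene-6-(2-methyl-1,3-dithian-2-yl)hex-3-yn-2-ol
Conditions: Pd(PPh3)4 (5 mol %), CuI (10 mol %), Et3N, THF, 45 °C
Reagents that add atoms: none
Why: Sonogashira coupling of a 2-bromoalkene with a terminal alkyne under mild amine conditions that should leave the carbinol centre of 5 and the thioacetal untouched.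

Step 3
Reactants: 6 (2S)-5-methylidene-6-(2-methyl-1,3-dithian-2-yl)hex-3-yn-2-ol
Product: 7 (2S,3E)-5-methylidene-6-(2-methyl-1,3-dithian-2-yl)hex-3-en-2-ol
Conditions: LiAlH4, THF, 0 → 45 °C; aq. potassium sodium tartrate
Reagents that add atoms: none
Why: Hydroxyl-directed trans-hydroalumination of a propargylic alcohol reduces only the alkyne and gives the (E)-alkene, leaving the 1,1-disubstituted alkene, the dithiane and the carbinol configuration unchanged.

Step 4
Reactants: 7 (2S,3E)-5-methylidene-6-(2-methyl-1,3-dithian-2-yl)hex-3-en-2-ol; 8 triethyl orthoacetate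
Product: 11 ethyl (3S,4E)-3-[3-(2-methyl-1,3-dithian-2-yl)prop-1-en-2-yl]hex-4-enoate, via mixed orthoester 9 (not isolated), via ketene acetal 10 (not isolated)
Conditions: MeC(OEt)3 (excess), EtCO2H (cat.), 135 °C, EtOH distilled off
Reagents that add atoms: none
Why: Johnson–Claisen rearrangement through a chair transition state with the carbinol methyl equatorial, which transfers the (S) carbinol configuration suprafacially to the new C4 centre as (S) and gives the (E)-propenyl group.

Step 5
Reactants: 11 ethyl (3S,4E)-3-[3-(2-methyl-1,3-dithian-2-yl)prop-1-en-2-yl]hex-4-enoate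
Product: 12 (3S,4E)-3-[3-(2-methyl-1,3-dithian-2-yl)prop-1-en-2-yl]hex-4-enal
Conditions: i-Bu2AlH (1.1 equiv), CH2Cl2, −78 °C; MeOH, then aq. potassium sodium tartrate
Reagents that add atoms: none
Why: Partial reduction of an ester with i-Bu2AlH at low temperature stops at the tetrahedral aluminium hemiacetal, which releases the aldehyde on work-up; C4 is not α to the carbonyl and cannot epimerise.

Step 6
Reactants: 12 (3S,4E)-3-[3-(2-methyl-1,3-dithian-2-yl)prop-1-en-2-yl]hex-4-enal
Product: 13 (3S)-4-methylidene-6-oxo-3-[(E)-prop-1-enyl]heptanal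
Conditions: MeI (excess), CaCO3, MeCN–H2O (9:1), 40 °C; used at once
Reagents that add atoms: water, O
Why: Alkylative hydrolysis of the 1,3-dithiane (S-methylation, ring opening, hydration) under CaCO3 buffering should unmask the ketone without acid or base strong enough to move the C3 methylidene into conjugation or to enolise the aldehyde.

Step 7
Reactants: 13 (3S)-4-methylidene-6-oxo-3-[(E)-prop-1-enyl]heptanal
Product: 14 (2S,5S)-2-hydroxy-2-methyl-4-methylidene-5-[(E)-prop-1-enyl]cyclohexan-1-one
Conditions: chiral N-C6F5 aminoindanol triazolium tetrafluoroborate (15 mol %), i-Pr2NEt (10 mol %), toluene (0.03 M), 23 °C, Ar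
Reagents that add atoms: none
Why: The triazolylidene adds to the C6 aldehyde and proton transfer gives the nucleophilic Breslow intermediate, which attacks the C1 ketone carbonyl; proton transfer to the new alkoxide and loss of the carbene give the α-hydroxy ketone (known reaction type: carbene-catalysed intramolecular crossed aldehyde–ketone benzoin cyclisation). The cyclohexane ring is closed in a 6-exo-trig mode by the C1–C6 bond. The new C1 stereocentre (S, hydroxyl trans to the C4 propenyl group) is set by the chiral triazolium, which fixes the face of the Breslow intermediate and, through the hydrogen-bonded proton-transfer array, the face of the ketone, in a chair transition state with the C4 propenyl group equatorial, the developing alkoxide pseudo-equatorial and the methyl axial beside the sp2 C3. The step needs chemoselectivity (aldehyde as acyl donor, ketone as acceptor, no homo-coupling, no aldol closure, no migration of the C3 methylidene into conjugation), which is secured because only the aldehyde can form a Breslow intermediate, because the 1,6-spacing makes the six-ring closure fast at high dilution, and because less base than azolium salt is used. C4 is not α to either carbonyl, so the single existing stereocentre cannot epimerise.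

Step 8
Reactants: 14 (2S,5S)-2-hydroxy-2-methyl-4-methylidene-5-[(E)-prop-1-enyl]cyclohexan-1-one
Product: 15 (1S,2S,4S)-1-methyl-5-methylidene-4-[(E)-prop-1-enyl]cyclohexane-1,2-diol
Conditions: Me4NBH(OAc)3, MeCN–AcOH (1:1), −25 °C
Reagents that add atoms: none
Why: Hydroxyl-directed triacetoxyborohydride reduction, in which the C1 tertiary hydroxyl exchanges onto boron and delivers hydride internally to the C6 carbonyl from its own face, so that the new C6 hydroxyl is trans to the C1 hydroxyl whatever the ring conformation.

Step 9
Reactants: 15 (1S,2S,4S)-1-methyl-5-methylidene-4-[(E)-prop-1-enyl]cyclohexane-1,2-diol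
Product: 17 (1S,4S,6R)-1-methyl-3-methylidene-4-[(E)-prop-1-enyl]-7-oxabicyclo[4.1.0]heptane, via secondary mesylate 16 (not isolated)
Conditions: MsCl (1.1 equiv), Et3N, CH2Cl2, −10 °C; then K2CO3, MeOH, 23 → 40 °C
Reagents that add atoms: none
Why: Selective sulfonylation of the secondary over the tertiary hydroxyl followed by intramolecular Williamson displacement, in which the C1 alkoxide attacks C6 from the rear in the diaxial conformer, inverts C6 and places the epoxide oxygen on the face of the original C1 hydroxyl.

Step 10
Reactants: 17 (1S,4S,6R)-1-methyl-3-methylidene-4-[(E)-prop-1-enyl]-7-oxabicyclo[4.1.0]heptane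
Product: 18 (1R,2R,5S)-2-chloro-2-methyl-4-methylidene-5-[(E)-prop-1-enyl]cyclohexan-1-ol
Conditions: TiCl4 (1.1 equiv), CH2Cl2, −78 °C, short reaction time; cold water quench
Reagents that add atoms: titanium tetrachloride, Cl[Ti](Cl)(Cl)Cl
Why: Lewis acid-promoted Markovnikov opening of a trisubstituted epoxide by chloride, which delivers chloride to the tertiary C1 with inversion in a trans-diaxial opening that keeps the C4 group equatorial, so that C1 becomes (R) with chlorine anti to the C6 hydroxyl.

Step 11
Reactants: 18 (1R,2R,5S)-2-chloro-2-methyl-4-methylidene-5-[(E)-prop-1-enyl]cyclohexan-1-ol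
Product: 19 (1R,2S,4S)-2-bromo-1-chloro-1-methyl-5-methylidene-4-[(E)-prop-1-enyl]cyclohexane
Conditions: CBr4, P(n-C8H17)3, toluene, 0 → 70 °C
Reagents that add atoms: carbon tetrabromide, BrC(Br)(Br)Br
Why: Appel reaction, in which the C6 alkoxyphosphonium ion is displaced by bromide in an SN2 process with inversion, placing bromine cis to the C1 chlorine, while the β-chlorine disfavours ionisation at C6.

Step 12
Reactants: 19 (1R,2S,4S)-2-bromo-1-chloro-1-methyl-5-methylidene-4-[(E)-prop-1-enyl]cyclohexane; 20 (E)-1,2-dichloroethene
Product: 21 (1R,2S,4S)-2-bromo-1-chloro-4-[(E)-2-chloroethenyl]-1-methyl-5-methylidenecyclohexane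
Conditions: 20 (5 equiv), Mo(NC6F5)(CHCMe2Ph)(NC4H2Me2-2,5)(OC6H3-2,6-(C6H2Et3-2,4,6)2) (10 mol %), benzene, 23 °C, N2
Reagents that add atoms: none
Why: Stereoretentive cross-metathesis of an (E)-1,2-disubstituted alkene with (E)-1,2-dichloroethene by a molybdenum monoaryloxide pyrrolide alkylidene should give the (E)-alkenyl chloride and volatile (E)-1-chloropropene, while the hindered 1,1-disubstituted methylidene and the alkyl halides stay untouched.

Step 13
Reactants: 21 (1R,2S,4S)-2-bromo-1-chloro-4-[(E)-2-chloroethenyl]-1-methyl-5-methylidenecyclohexane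
Product: 22 (1R,2S,4S,5R)-1,4-dibromo-5-chloro-2-[(E)-2-chloroethenyl]-1,5-dimethylcyclohexane
Conditions: anhydrous HBr, CH2Cl2, −78 °C, dark
Reagents that add atoms: hydrogen bromide, Br
Why: Markovnikov ionic addition of HBr, in which protonation of the 1,1-disubstituted alkene gives the tertiary C3 cation (the chloroalkene is too electron-poor to compete) and bromide is expected to enter from the equatorial direction, trans to the C4 chlorovinyl group, because the axial trajectory is blocked by the syn-axial C1 chlorine, setting C3 as (R).

**Compound list**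

1 | 2-methyl-1,3-dithiane | CC1SCCCS1 | starting material
2 | 2,3-dibromoprop-1-ene | C=C(Br)CBr | starting material
3 | 2-lithio-2-methyl-1,3-dithiane | [Li]C1(C)SCCCS1 | intermediate
4 | 2-(2-bromoprop-2-en-1-yl)-2-methyl-1,3-dithiane | CC1(CC(Br)=C)SCCCS1 | intermediate
5 | (S)-but-3-yn-2-ol | C[C@H](O)C#C | starting material
6 | (2S)-5-methylidene-6-(2-methyl-1,3-dithian-2-yl)hex-3-yn-2-ol | C[C@H](O)C#CC(=C)CC1(C)SCCCS1 | intermediate
7 | (2S,3E)-5-methylidene-6-(2-methyl-1,3-dithian-2-yl)hex-3-en-2-ol | C[C@H](O)/C=C/C(=C)CC1(C)SCCCS1 | intermediate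
8 | triethyl orthoacetate | CCOC(C)(OCC)OCC | starting material
9 | (2S,3E)-2-(1,1-diethoxyethoxy)-5-methylidene-6-(2-methyl-1,3-dithian-2-yl)hex-3-ene (mixed orthoester) | CCOC(C)(OCC)O[C@@H](C)/C=C/C(=C)CC1(C)SCCCS1 | intermediate
10 | (2S,3E)-2-[(1-ethoxyethenyl)oxy]-5-methylidene-6-(2-methyl-1,3-dithian-2-yl)hex-3-ene (ketene acetal) | C=C(OCC)O[C@@H](C)/C=C/C(=C)CC1(C)SCCCS1 | intermediate
11 | ethyl (3S,4E)-3-[3-(2-methyl-1,3-dithian-2-yl)prop-1-en-2-yl]hex-4-enoate | CCOC(=O)C[C@@H](/C=C/C)C(=C)CC1(C)SCCCS1 | intermediate
12 | (3S,4E)-3-[3-(2-methyl-1,3-dithian-2-yl)prop-1-en-2-yl]hex-4-enal | O=CC[C@@H](/C=C/C)C(=C)CC1(C)SCCCS1 | intermediate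
13 | (3S)-4-methylidene-6-oxo-3-[(E)-prop-1-enyl]heptanal | CC(=O)CC(=C)[C@H](/C=C/C)CC=O | intermediate
14 | (2S,5S)-2-hydroxy-2-methyl-4-methylidene-5-[(E)-prop-1-enyl]cyclohexan-1-one | O[C@@]1(C)CC(=C)[C@H](/C=C/C)CC1=O | intermediate
15 | (1S,2S,4S)-1-methyl-5-methylidene-4-[(E)-prop-1-enyl]cyclohexane-1,2-diol | O[C@@]1(C)CC(=C)[C@H](/C=C/C)C[C@@H]1O | intermediate
16 | (1S,2S,5S)-2-hydroxy-2-methyl-4-methylidene-5-[(E)-prop-1-enyl]cyclohexyl methanesulfonate | O[C@@]1(C)CC(=C)[C@H](/C=C/C)C[C@@H]1OS(C)(=O)=O | intermediate
17 | (1S,4S,6R)-1-methyl-3-methylidene-4-[(E)-prop-1-enyl]-7-oxabicyclo[4.1.0]heptane | C[C@]12CC(=C)[C@H](/C=C/C)C[C@H]1O2 | intermediate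
18 | (1R,2R,5S)-2-chloro-2-methyl-4-methylidene-5-[(E)-prop-1-enyl]cyclohexan-1-ol | C[C@@]1(Cl)CC(=C)[C@H](/C=C/C)C[C@H]1O | intermediate
19 | (1R,2S,4S)-2-bromo-1-chloro-1-methyl-5-methylidene-4-[(E)-prop-1-enyl]cyclohexane | C[C@@]1(Cl)CC(=C)[C@H](/C=C/C)C[C@@H]1Br | intermediate
20 | (E)-1,2-dichloroethene | Cl/C=C/Cl | starting material
21 | (1R,2S,4S)-2-bromo-1-chloro-4-[(E)-2-chloroethenyl]-1-methyl-5-methylidenecyclohexane | C[C@@]1(Cl)CC(=C)[C@H](/C=C/Cl)C[C@@H]1Br | intermediate
22 | (1R,2S,4S,5R)-1,4-dibromo-5-chloro-2-[(E)-2-chloroethenyl]-1,5-dimethylcyclohexane | C[C@@]1(Cl)C[C@@](C)(Br)[C@H](/C=C/Cl)C[C@@H]1Br | target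

**Step count**

Total step count: 13. Longest linear sequence: 13 steps (1 to 22); compounds 2, 5, 8 and 20 are commercial and enter directly.

**Steps most likely to fail**

Step 11 (bromide displacement at C6). The rear-side attack at C6 is hindered by the adjacent fully substituted C1. It may be outrun by anti elimination towards C5, or by participation of the anti-periplanar C1 chlorine, which would give retention or transposition of the halogens. The fallback sets out from 18 and separates activation from displacement. Triflation (Tf2O, pyridine, CH2Cl2, −30 °C) gives (1R,2R,5S)-2-chloro-2-methyl-4-methylidene-5-[(E)-prop-1-enyl]cyclohexyl trifluoromethanesulfonate F2. This isolated sulfonate is then displaced by a soluble bromide (n-Bu4NBr, toluene, 0 → 23 °C) under non-ionising conditions with inversion. The fallback comes back to the route at 19.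

Step 7 (key benzoin closure). The amine base or the free carbene may move the C3 methylidene into conjugation with the ketone or trigger aldol closure before the carbene adds. The catalyst may also prove mismatched with the C4 centre and give poor facial selectivity at the ketone. The fallback sets out from 13 and uses no base. A McMurry coupling of the two carbonyl groups (TiCl3(DME)1.5, Zn–Cu couple, DME, reflux, slow addition) gives (4S)-1-methyl-5-methylidene-4-[(E)-prop-1-enyl]cyclohex-1-ene F1. A Jacobsen–Katsuki epoxidation follows, using [N,N'-bis(3,5-di-tert-butylsalicylidene)-1,2-cyclohexanediaminato]MnCl, aqueous NaOCl and 4-phenylpyridine N-oxide in CH2Cl2 at 0 °C. The catalyst antipode is chosen to deliver oxygen to the ring face trans to the C4 propenyl group. It should oxidise only the trisubstituted ring alkene, since trans-1,2-disubstituted and 1,1-disubstituted alkenes are poor substrates. The fallback comes back to the route at 17.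

Step 13 (HBr addition at C3). Capture of the C3 cation may show poor facial selectivity, and reversible ionisation of the tertiary bromide may erode a kinetic preference, so that the C3 epimer forms alongside the target. The fallback sets out from 21 and replaces the ion pair by a tertiary radical. A hydrogen-atom-transfer hydrobromination (Co(acac)2, t-BuOOH, Et3SiH, p-toluenesulfonyl bromide, 23 °C) transfers bromine irreversibly from a bulky donor, which should approach anti to the axial C1 chlorine. It comes back to the route at 22 and forms no further compound (F0).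

**Further compounds**

F1 | step 7 | (4S)-1-methyl-5-methylidene-4-[(E)-prop-1-enyl]cyclohex-1-ene | CC1=CC[C@@H](/C=C/C)C(=C)C1
F2 | step 11 | (1R,2R,5S)-2-chloro-2-methyl-4-methylidene-5-[(E)-prop-1-enyl]cyclohexyl trifluoromethanesulfonate | C[C@@]1(Cl)CC(=C)[C@H](/C=C/C)C[C@H]1OS(=O)(=O)C(F)(F)F
F0 | step 13 | none | none
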